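**Plan**

1. Retrosynthesis (ring numbering: C1 bears CO2H; alkenes C1=C2, C5=C6, C11=C12; stereocenter C8): add a temporary PhSO2 group at C13, cut the ring bond C13–C14, then C1–C2, then C12–C13 with C11–CH3, then the side-chain bonds C3′–C4′ and C2′–CH3, and last C7–C8.
2. Enabling feature: C14 is the CH2 on the α-carbon C1 of the 2-alkylidene ester C1=C2, that is, the SN2′ terminus of a Morita–Baylis–Hillman adduct of a C2 aldehyde with methyl acrylate. C13 is allylic to C11=C12, so a sulfone there gives the carbanion; C13–C14 is the central bond of the 1,5-diene C11=C12/C1=C2.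
3. Forward: neryl acetate gives the Z-allylic bromide 5 and hex-5-ynoic acid gives imide 12; enolate alkylation joins them (C7–C8). The imide carbon becomes an alkyne that is carboaluminated and prenylated (side chain). The second alkyne is carboaluminated and hydroxymethylated, then turned into the allylic sulfone; the other chain end becomes the Morita–Baylis–Hillman carbonate 30.
4. The only ring, the 14-membered carbocycle, closes in step 19 by sulfonyl-carbanion SN2′ attack; ester hydrolysis and palladium-catalysed hydride desulfonylation finish the route.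
5. Stereochemistry: C8 (R) from the (S)-4-benzyloxazolidinone enolate alkylation; C5=C6 (Z) from nerol; C11=C12 and C2′=C3′ (E) from syn carboalumination; C1=C2 (E) from the elimination in the key step.

Key step: step 19

Remark: C3 of 29 and 30 and C13 of 33 and 34 are formed without control and carried as epimer mixtures (no descriptor in the SMILES), because both centers are later flattened or removed.

**Route**

Step 1
Reactants: 1 neryl acetate [(2Z)-3,7-dimethylocta-2,6-dien-1-yl acetate]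
Product: 2 (2Z)-6-hydroxy-3-methylhex-2-en-1-yl acetate
Conditions: O3 (1.0 equiv), pyridine, CH2Cl2–MeOH, −78 °C; then NaBH4, −78 → 0 °C
Reagents that add atoms: ozone, O=[O+][O-]
Why: Chemoselective ozonolysis with reductive work-up; the C6=C7 alkene is the electron-richer one because the allylic acetoxy group deactivates C2=C3, so the Z alkene should stay intact.

Step 2
Reactants: 2 (2Z)-6-hydroxy-3-methylhex-2-en-1-yl acetate
Product: 3 (2Z)-6-[(tert-butyldiphenylsilyl)oxy]-3-methylhex-2-en-1-yl acetate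
Conditions: t-BuPh2SiCl, imidazole, DMF, rt
Reagents that add atoms: tert-butyl(chloro)diphenylsilane, CC(C)(C)[Si](Cl)(c1ccccc1)c1ccccc1
Why: Standard silylation of a primary alcohol; the silyl ether must survive base, hydride and AlMe3 in steps 3–11.

Step 3
Reactants: 3 (2Z)-6-[(tert-butyldiphenylsilyl)oxy]-3-methylhex-2-en-1-yl acetate
Product: 4 (2Z)-6-[(tert-butyldiphenylsilyl)oxy]-3-methylhex-2-en-1-ol
Conditions: K2CO3 (0.2 equiv), MeOH, 0 °C → rt
Reagents that add atoms: none
Why: Base-catalysed transesterification removes the acetate without touching the silyl ether or the Z alkene.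

Step 4
Reactants: 4 (2Z)-6-[(tert-butyldiphenylsilyl)oxy]-3-methylhex-2-en-1-ol
Product: 5 {[(4Z)-6-bromo-4-methylhex-4-en-1-yl]oxy}(tert-butyl)diphenylsilane
Conditions: CBr4, PPh3, CH2Cl2, 0 °C
Reagents that add atoms: tetrabromomethane, BrC(Br)(Br)Br
Why: Appel bromination of a primary allylic alcohol proceeds by SN2 at the CH2 carbon, so the Z geometry should be kept, as in the nerol series.

Step 5
Reactants: 6 hex-5-ynoic acid
Product: 9 6-(triisopropylsilyl)hex-5-ynoic acid, via dilithium carboxylate acetylide 7 (not isolated), via triisopropylsilyl ester 8 (not isolated)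
Conditions: LiN(i-Pr)2 (2.2 equiv), THF, −78 → 0 °C; i-Pr3SiCl (2.2 equiv), → rt; then 1 M HCl, THF, rt
Reagents that add atoms: chlorotriisopropylsilane, CC(C)[Si](Cl)(C(C)C)C(C)C
Why: C-silylation of the acetylide masks this alkyne so that only the alkyne made in step 10 is carboaluminated in step 11; the silyl ester formed alongside is hydrolysed in the acidic work-up.

Step 6
Reactants: 9 6-(triisopropylsilyl)hex-5-ynoic acid; 10 (4S)-4-benzyl-1,3-oxazolidin-2-one
Product: 12 (4S)-4-benzyl-3-[6-(triisopropylsilyl)hex-5-ynoyl]-1,3-oxazolidin-2-one, via mixed pivalic anhydride 11 (not isolated)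
Conditions: t-BuCOCl, Et3N, THF, −20 °C; then 10, LiCl, rt
Reagents that add atoms: none
Why: N-Acylation of the oxazolidinone through the mixed anhydride is the standard entry to the alkylation substrate.

Step 7
Reactants: 12 (4S)-4-benzyl-3-[6-(triisopropylsilyl)hex-5-ynoyl]-1,3-oxazolidin-2-one; 5 {[(4Z)-6-bromo-4-methylhex-4-en-1-yl]oxy}(tert-butyl)diphenylsilane
Product: 14 (4S)-4-benzyl-3-[(2R)-2-{(2Z)-6-[(tert-butyldiphenylsilyl)oxy]-3-methylhex-2-en-1-yl}-6-(triisopropylsilyl)hex-5-ynoyl]-1,3-oxazolidin-2-one, via sodium Z-enolate 13 (not isolated)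
Conditions: NaN(SiMe3)2 (1.1 equiv), THF, −78 °C; then 5 (1.5 equiv), −78 → −40 °C
Reagents that add atoms: none
Why: Evans asymmetric alkylation; the chelated Z-enolate is attacked by the reactive allylic bromide on the face opposite the benzyl group, which should set the new stereocenter as R (the future ring C8).

Step 8
Reactants: 14 the alkylated imide
Product: 15 (2R)-2-{(2Z)-6-[(tert-butyldiphenylsilyl)oxy]-3-methylhex-2-en-1-yl}-6-(triisopropylsilyl)hex-5-yn-1-ol
Conditions: LiBH4, H2O (1.1 equiv), Et2O, 0 °C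
Reagents that add atoms: none
Why: Reductive cleavage of the N-acyloxazolidinone gives the primary alcohol and releases the auxiliary without touching the α-stereocenter.

Step 9
Reactants: 15 the primary alcohol
Product: 16 (2R)-2-{(2Z)-6-[(tert-butyldiphenylsilyl)oxy]-3-methylhex-2-en-1-yl}-6-(triisopropylsilyl)hex-5-ynal
Conditions: Dess–Martin periodinane, NaHCO3, CH2Cl2, 0 °C → rt
Reagents that add atoms: none
Why: Buffered Dess–Martin oxidation is mild enough to give the α-branched aldehyde without epimerisation.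

Step 10
Reactants: 16 the aldehyde
Product: 17 (3R)-3-{(2Z)-6-[(tert-butyldiphenylsilyl)oxy]-3-methylhex-2-en-1-yl}-7-(triisopropylsilyl)hepta-1,6-diyne
Conditions: dimethyl (1-diazo-2-oxopropyl)phosphonate, K2CO3, MeOH, 0 °C → rt
Reagents that add atoms: dimethyl (1-diazo-2-oxopropyl)phosphonate, CC(=O)C(=[N+]=[N-])P(=O)(OC)OC
Why: Seyferth–Gilbert homologation under Ohira–Bestmann conditions turns the aldehyde into a terminal alkyne; the triisopropylsilyl alkyne and the α-alkyl stereocenter should tolerate K2CO3/MeOH.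

Step 11
Reactants: 17 the diyne; 18 prenyl bromide (1-bromo-3-methylbut-2-ene)
Product: 20 tert-butyl{[(4Z,7R,8E)-4,8,12-trimethyl-7-[4-(triisopropylsilyl)but-3-yn-1-yl]trideca-4,8,11-trien-1-yl]oxy}diphenylsilane, via alkenyl(dimethyl)alane 19 (not isolated)
Conditions: AlMe3 (2.5 equiv), Cp2ZrCl2 (0.5 equiv), CH2Cl2, 0 °C → rt; then 18 (3 equiv), Pd(PPh3)4 (5 mol %), THF, rt
Reagents that add atoms: trimethylaluminium, C[Al](C)C
Why: Negishi zirconium-catalysed carboalumination adds CH3 and Al syn across the terminal alkyne only (the silyl alkyne is inert), and cross-coupling of the alkenylalane with the allylic bromide under zerovalent palladium catalysis joins the unsubstituted prenyl terminus with retention, which should give the E-configured skipped diene.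

Step 12
Reactants: 20 the bis-silylated triene
Product: 21 (4Z,7R,8E)-7-(but-3-yn-1-yl)-4,8,12-trimethyltrideca-4,8,11-trien-1-ol
Conditions: Bu4NF·3H2O (3.5 equiv), THF, rt
Reagents that add atoms: none
Why: Fluoride removes the alkynyl silyl group and the silyl ether in one operation.

Step 13
Reactants: 21 the alkynol
Product: 24 (2E,6R,8Z)-3,9-dimethyl-6-[(2E)-6-methylhepta-2,5-dien-2-yl]dodeca-2,8-diene-1,12-diol, via alkenyl(dimethyl)alane 22 (not isolated), via lithium alkenylaluminate 23 (not isolated)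
Conditions: AlMe3 (3.5 equiv), Cp2ZrCl2 (0.5 equiv), CH2Cl2, rt; evaporation of excess AlMe3; then n-BuLi (1.2 equiv), THF, −78 °C; (CH2O)n, → rt
Reagents that add atoms: trimethylaluminium, C[Al](C)C; formaldehyde (as paraformaldehyde), C=O
Why: A second Negishi carboalumination (the free hydroxyl is carried as its aluminium alkoxide) followed by hydroxymethylation of the aluminate should give the E-trisubstituted allylic alcohol, the geraniol-type construction.

Step 14
Reactants: 24 the diol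
Product: 25 (4Z,7R,8E)-7-[(3E)-5-chloro-3-methylpent-3-en-1-yl]-4,8,12-trimethyltrideca-4,8,11-trien-1-ol
Conditions: N-chlorosuccinimide (1.15 equiv), Me2S (1.3 equiv), CH2Cl2, −40 → 0 °C
Reagents that add atoms: N-chlorosuccinimide, O=C1CCC(=O)N1Cl
Why: Corey–Kim chlorination is selective for allylic hydroxyls because only the allylic alkoxysulfonium ion is displaced by chloride at low temperature, while the saturated one reverts to the alcohol on work-up; no allylic transposition is expected.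

Step 15
Reactants: 25 the allylic chloride
Product: 26 (4Z,7R,8E)-4,8,12-trimethyl-7-[(3E)-3-methyl-5-(phenylsulfonyl)pent-3-en-1-yl]trideca-4,8,11-trien-1-ol
Conditions: PhSO2Na (1.5 equiv), Bu4NI (0.1 equiv), DMF, rt
Reagents that add atoms: sodium benzenesulfinate, [Na+].[O-]S(=O)c1ccccc1
Why: SN2 S-alkylation of the sulfinate by the primary allylic chloride should give the E-allylic sulfone that will carry the carbanion.

Step 16
Reactants: 26 the sulfone alcohol
Product: 27 (4Z,7R,8E)-4,8,12-trimethyl-7-[(3E)-3-methyl-5-(phenylsulfonyl)pent-3-en-1-yl]trideca-4,8,11-trienal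
Conditions: Dess–Martin periodinane, NaHCO3, CH2Cl2, 0 °C → rt
Reagents that add atoms: none
Why: Dess–Martin oxidation of the remaining primary alcohol tolerates the sulfone and the four trisubstituted alkenes.

Step 17
Reactants: 27 the sulfone aldehyde; 28 methyl acrylate
Product: 29 methyl (6Z,9R,10E)-3-hydroxy-6,10,14-trimethyl-2-methylidene-9-[(3E)-3-methyl-5-(phenylsulfonyl)pent-3-en-1-yl]pentadeca-6,10,13-trienoate (both C3 epimers)
Conditions: 28 (10 equiv), DABCO (1.0 equiv), MeOH (3 equiv), rt, 3–5 d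
Reagents that add atoms: none
Why: Morita–Baylis–Hillman reaction of an unhindered aliphatic aldehyde; DABCO is too weak a base to deprotonate the sulfone, and the uncontrolled carbinol center is destroyed in step 19.

Step 18
Reactants: 29 the Morita–Baylis–Hillman alcohol
Product: 30 methyl (6Z,9R,10E)-3-[(tert-butoxycarbonyl)oxy]-6,10,14-trimethyl-2-methylidene-9-[(3E)-3-methyl-5-(phenylsulfonyl)pent-3-en-1-yl]pentadeca-6,10,13-trienoate (both C3 epimers)
Conditions: Boc2O (1.5 equiv), DMAP (0.1 equiv), CH2Cl2, 0 °C → rt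
Reagents that add atoms: di-tert-butyl dicarbonate, CC(C)(C)OC(=O)OC(=O)OC(C)(C)C
Why: Standard preparation of a Morita–Baylis–Hillman carbonate; a carbonate is chosen as leaving group because it has no enolisable hydrogen.

Step 19
Reactants: 30 the Morita–Baylis–Hillman carbonate
Product: 33 methyl (1E,5Z,8R,11E)-5,11-dimethyl-8-[(2E)-6-methylhepta-2,5-dien-2-yl]-13-(phenylsulfonyl)cyclotetradeca-1,5,11-triene-1-carboxylate (both C13 epimers), via potassium sulfonyl carbanion 31 (not isolated), via macrocyclic ester enolate 32 (not isolated)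
Conditions: KN(SiMe3)2 (1.1 equiv) added over 1 h to 30 in THF (0.002 M), −78 °C, then → 0 °C; AcOH quench
Reagents that add atoms: none
Why: Proposed new method: KN(SiMe3)2 removes the proton α to the sulfone (the only C–H of pKa near 22), the α-carbon of the allyl sulfonyl anion adds to the unsubstituted CH2 terminus of the acrylate, and the ester enolate 32 expels tert-butyl carbonate from the neighbouring carbon (E1cB), so the C13–C14 bond, the ring and the C1=C2 alkene form in one operation. The closest known reaction types are the intermolecular SN2′ alkylation of stabilised carbanions by Morita–Baylis–Hillman acetates and carbonates, which gives (E)-2-alkylidene esters, and the sulfonyl-carbanion macrocyclisation onto allylic halides used for 14-membered terpenoid carbocycles; their combination in a ring-closing mode is not documented. The only ring closed is the 14-membered carbocycle, by 14-endo-trig attack in which both acrylate alkene carbons end up in the ring. The one new stereocenter, C13 bearing the sulfone, is not controlled and need not be, because step 21 removes it; C8 is not touched. The E geometry at C1=C2 should follow from the elimination conformer that keeps the C3 chain away from the enolate oxygens (allylic strain), which is also the thermodynamically preferred trisubstituted enoate. The step needs α- over γ-attack of the ambident anion and cyclisation over oligomerisation; γ-attack would build a quaternary carbon in a 12-membered ring and is disfavoured sterically, and the high dilution secures ring closure.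

Step 20
Reactants: 33 the macrocyclic sulfone ester
Product: 34 (1E,5Z,8R,11E)-5,11-dimethyl-8-[(2E)-6-methylhepta-2,5-dien-2-yl]-13-(phenylsulfonyl)cyclotetradeca-1,5,11-triene-1-carboxylic acid (both C13 epimers)
Conditions: LiOH (5 equiv), THF–MeOH–H2O (3:1:1), rt → 40 °C; then 1 M HCl to pH 3
Reagents that add atoms: lithium hydroxide, [Li+].[OH-]
Why: Saponification before the hydride step turns the conjugated ester into a carboxylate, which LiBHEt3 should neither reduce nor attack in a conjugate sense.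

Step 21
Reactants: 34 the macrocyclic sulfone acid
Product: 35 (1E,5Z,8R,11E)-5,11-dimethyl-8-[(2E)-6-methylhepta-2,5-dien-2-yl]cyclotetradeca-1,5,11-triene-1-carboxylic acid (target)
Conditions: Pd(dppp)Cl2 (0.1 equiv), LiBHEt3 (4 equiv), THF, 0 °C → rt; then aq. NH4Cl, 1 M HCl
Reagents that add atoms: none
Why: Palladium-catalysed reductive desulfonylation of an allylic sulfone: zerovalent palladium, formed in situ from the divalent precatalyst, ionises the allylic C–S bond and hydride is delivered to the less substituted allyl terminus C13, which should leave C11=C12 in place with E geometry; the first equivalent of hydride only deprotonates the acid.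

**Compound list**

1 | neryl acetate, (2Z)-3,7-dimethylocta-2,6-dien-1-yl acetate | CC(C)=CCC/C(C)=C\COC(C)=O | starting material
2 | (2Z)-6-hydroxy-3-methylhex-2-en-1-yl acetate | CC(=O)OC/C=C(C)\CCCO | intermediate
3 | (2Z)-6-[(tert-butyldiphenylsilyl)oxy]-3-methylhex-2-en-1-yl acetate | CC(=O)OC/C=C(C)\CCCO[Si](c1ccccc1)(c1ccccc1)C(C)(C)C | intermediate
4 | (2Z)-6-[(tert-butyldiphenylsilyl)oxy]-3-methylhex-2-en-1-ol | OC/C=C(C)\CCCO[Si](c1ccccc1)(c1ccccc1)C(C)(C)C | intermediate
5 | {[(4Z)-6-bromo-4-methylhex-4-en-1-yl]oxy}(tert-butyl)diphenylsilane | BrC/C=C(C)\CCCO[Si](c1ccccc1)(c1ccccc1)C(C)(C)C | intermediate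
6 | hex-5-ynoic acid | C#CCCCC(=O)O | starting material
7 | dilithium carboxylate acetylide of hex-5-ynoic acid | [Li+].[Li+].[C-]#CCCCC(=O)[O-] | intermediate (not isolated)
8 | triisopropylsilyl 6-(triisopropylsilyl)hex-5-ynoate | CC(C)[Si](C#CCCCC(=O)O[Si](C(C)C)(C(C)C)C(C)C)(C(C)C)C(C)C | intermediate (not isolated)
9 | 6-(triisopropylsilyl)hex-5-ynoic acid | CC(C)[Si](C#CCCCC(=O)O)(C(C)C)C(C)C | intermediate
10 | (4S)-4-benzyl-1,3-oxazolidin-2-one | O=C1N[C@@H](Cc2ccccc2)CO1 | starting material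
11 | 6-(triisopropylsilyl)hex-5-ynoic pivalic anhydride | CC(C)[Si](C#CCCCC(=O)OC(=O)C(C)(C)C)(C(C)C)C(C)C | intermediate (not isolated)
12 | (4S)-4-benzyl-3-[6-(triisopropylsilyl)hex-5-ynoyl]-1,3-oxazolidin-2-one | CC(C)[Si](C#CCCCC(=O)N1[C@@H](Cc2ccccc2)COC1=O)(C(C)C)C(C)C | intermediate
13 | sodium Z-enolate of 12 | CC(C)[Si](C#CCC/C=C(\[O-])N1[C@@H](Cc2ccccc2)COC1=O)(C(C)C)C(C)C.[Na+] | intermediate (not isolated)
14 | (4S)-4-benzyl-3-[(2R)-2-{(2Z)-6-[(tert-butyldiphenylsilyl)oxy]-3-methylhex-2-en-1-yl}-6-(triisopropylsilyl)hex-5-ynoyl]-1,3-oxazolidin-2-one | CC(C)[Si](C#CCC[C@H](C/C=C(C)\CCCO[Si](c1ccccc1)(c1ccccc1)C(C)(C)C)C(=O)N1[C@@H](Cc2ccccc2)COC1=O)(C(C)C)C(C)C | intermediate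
15 | (2R)-2-{(2Z)-6-[(tert-butyldiphenylsilyl)oxy]-3-methylhex-2-en-1-yl}-6-(triisopropylsilyl)hex-5-yn-1-ol | CC(C)[Si](C#CCC[C@H](C/C=C(C)\CCCO[Si](c1ccccc1)(c1ccccc1)C(C)(C)C)CO)(C(C)C)C(C)C | intermediate
16 | (2R)-2-{(2Z)-6-[(tert-butyldiphenylsilyl)oxy]-3-methylhex-2-en-1-yl}-6-(triisopropylsilyl)hex-5-ynal | CC(C)[Si](C#CCC[C@H](C/C=C(C)\CCCO[Si](c1ccccc1)(c1ccccc1)C(C)(C)C)C=O)(C(C)C)C(C)C | intermediate
17 | (3R)-3-{(2Z)-6-[(tert-butyldiphenylsilyl)oxy]-3-methylhex-2-en-1-yl}-7-(triisopropylsilyl)hepta-1,6-diyne | CC(C)[Si](C#CCC[C@H](C/C=C(C)\CCCO[Si](c1ccccc1)(c1ccccc1)C(C)(C)C)C#C)(C(C)C)C(C)C | intermediate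
18 | prenyl bromide, 1-bromo-3-methylbut-2-ene | CC(C)=CCBr | starting material
19 | (E)-alkenyl(dimethyl)alane from 17 | C[Al](C)/C=C(\C)[C@H](CCC#C[Si](C(C)C)(C(C)C)C(C)C)C/C=C(C)\CCCO[Si](c1ccccc1)(c1ccccc1)C(C)(C)C | intermediate (not isolated)
20 | tert-butyl{[(4Z,7R,8E)-4,8,12-trimethyl-7-[4-(triisopropylsilyl)but-3-yn-1-yl]trideca-4,8,11-trien-1-yl]oxy}diphenylsilane | CC(C)=CC/C=C(\C)[C@H](CCC#C[Si](C(C)C)(C(C)C)C(C)C)C/C=C(C)\CCCO[Si](c1ccccc1)(c1ccccc1)C(C)(C)C | intermediate
21 | (4Z,7R,8E)-7-(but-3-yn-1-yl)-4,8,12-trimethyltrideca-4,8,11-trien-1-ol | CC(C)=CC/C=C(\C)[C@H](CCC#C)C/C=C(C)\CCCO | intermediate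
22 | (E)-alkenyl(dimethyl)alane with dimethylaluminium alkoxide from 21 | CC(C)=CC/C=C(\C)[C@H](CC/C(C)=C/[Al](C)C)C/C=C(C)\CCCO[Al](C)C | intermediate (not isolated)
23 | lithium butyl(dimethyl)alkenylaluminate from 22 | CC(C)=CC/C=C(\C)[C@H](CC/C(C)=C/[Al-](C)(C)CCCC)C/C=C(C)\CCCO[Al](C)C.[Li+] | intermediate (not isolated)
24 | (2E,6R,8Z)-3,9-dimethyl-6-[(2E)-6-methylhepta-2,5-dien-2-yl]dodeca-2,8-diene-1,12-diol | CC(C)=CC/C=C(\C)[C@H](CC/C(C)=C/CO)C/C=C(C)\CCCO | intermediate
25 | (4Z,7R,8E)-7-[(3E)-5-chloro-3-methylpent-3-en-1-yl]-4,8,12-trimethyltrideca-4,8,11-trien-1-ol | CC(C)=CC/C=C(\C)[C@H](CC/C(C)=C/CCl)C/C=C(C)\CCCO | intermediate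
26 | (4Z,7R,8E)-4,8,12-trimethyl-7-[(3E)-3-methyl-5-(phenylsulfonyl)pent-3-en-1-yl]trideca-4,8,11-trien-1-ol | CC(C)=CC/C=C(\C)[C@H](CC/C(C)=C/CS(=O)(=O)c1ccccc1)C/C=C(C)\CCCO | intermediate
27 | (4Z,7R,8E)-4,8,12-trimethyl-7-[(3E)-3-methyl-5-(phenylsulfonyl)pent-3-en-1-yl]trideca-4,8,11-trienal | CC(C)=CC/C=C(\C)[C@H](CC/C(C)=C/CS(=O)(=O)c1ccccc1)C/C=C(C)\CCC=O | intermediate
28 | methyl acrylate | C=CC(=O)OC | starting material
29 | methyl (6Z,9R,10E)-3-hydroxy-6,10,14-trimethyl-2-methylidene-9-[(3E)-3-methyl-5-(phenylsulfonyl)pent-3-en-1-yl]pentadeca-6,10,13-trienoate (both C3 epimers) | CC(C)=CC/C=C(\C)[C@H](CC/C(C)=C/CS(=O)(=O)c1ccccc1)C/C=C(C)\CCC(O)C(=C)C(=O)OC | intermediate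
30 | methyl (6Z,9R,10E)-3-[(tert-butoxycarbonyl)oxy]-6,10,14-trimethyl-2-methylidene-9-[(3E)-3-methyl-5-(phenylsulfonyl)pent-3-en-1-yl]pentadeca-6,10,13-trienoate (both C3 epimers) | CC(C)=CC/C=C(\C)[C@H](CC/C(C)=C/CS(=O)(=O)c1ccccc1)C/C=C(C)\CCC(OC(=O)OC(C)(C)C)C(=C)C(=O)OC | intermediate
31 | potassium α-sulfonyl carbanion of 30 | CC(C)=CC/C=C(\C)[C@H](CC/C(C)=C/[CH-]S(=O)(=O)c1ccccc1)C/C=C(C)\CCC(OC(=O)OC(C)(C)C)C(=C)C(=O)OC.[K+] | intermediate (not isolated)
32 | potassium ester enolate of the cyclised adduct (14-membered ring, carbonate still in place) | CC(C)=CC/C=C(\C)[C@H]1C/C=C(/C)CCC(OC(=O)OC(C)(C)C)C(=C([O-])OC)CC(S(=O)(=O)c2ccccc2)/C=C(\C)CC1.[K+] | intermediate (not isolated)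
33 | methyl (1E,5Z,8R,11E)-5,11-dimethyl-8-[(2E)-6-methylhepta-2,5-dien-2-yl]-13-(phenylsulfonyl)cyclotetradeca-1,5,11-triene-1-carboxylate (both C13 epimers) | CC(C)=CC/C=C(\C)[C@H]1C/C=C(/C)CC/C=C(/C(=O)OC)CC(S(=O)(=O)c2ccccc2)/C=C(\C)CC1 | intermediate
34 | (1E,5Z,8R,11E)-5,11-dimethyl-8-[(2E)-6-methylhepta-2,5-dien-2-yl]-13-(phenylsulfonyl)cyclotetradeca-1,5,11-triene-1-carboxylic acid (both C13 epimers) | CC(C)=CC/C=C(\C)[C@H]1C/C=C(/C)CC/C=C(/C(=O)O)CC(S(=O)(=O)c2ccccc2)/C=C(\C)CC1 | intermediate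
35 | (1E,5Z,8R,11E)-5,11-dimethyl-8-[(2E)-6-methylhepta-2,5-dien-2-yl]cyclotetradeca-1,5,11-triene-1-carboxylic acid | CC(C)=CC/C=C(\C)[C@H]1C/C=C(/C)CC/C=C(/C(=O)O)CC/C=C(\C)CC1 | target

**Step count and risks**

Total step count: 21. Longest linear sequence: 19 steps (steps 1–4, then 7–21).

Steps most likely to fail:

1. Step 19 (key step). What may go wrong: oligomerisation instead of ring closure, attack through the γ-carbon of the ambident anion, poor E/Z control in the elimination, or loss of the carbonate to the base. Fallback (known chemistry, ring closed at C1=C2 instead): the fallback sets out from 26. Treatment with n-BuLi (2.1 equiv, THF, −78 °C) should give the alkoxide/sulfonyl-carbanion dianion, which adds through carbon to methyl 2-(diethoxyphosphoryl)acrylate (Michael addition) to give methyl (5E,9R,10E)-2-(diethoxyphosphoryl)-9-[(2Z)-6-hydroxy-3-methylhex-2-en-1-yl]-6,10,14-trimethyl-4-(phenylsulfonyl)pentadeca-5,10,13-trienoate F1. Dess–Martin oxidation should then give the aldehyde methyl (5E,9R,10E)-2-(diethoxyphosphoryl)-6,10,14-trimethyl-9-[(2Z)-3-methyl-6-oxohex-2-en-1-yl]-4-(phenylsulfonyl)pentadeca-5,10,13-trienoate F2. An intramolecular Horner–Wadsworth–Emmons reaction under Masamune–Roush conditions (LiCl, DBU, MeCN, 0.002 M) should close the 14-membered ring with the E-selectivity usual for 2-alkyl phosphonoacetates, and the route is rejoined at 33.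

2. Step 21. What may go wrong: reduction of the carboxyl group, hydride delivery to the tertiary allyl terminus (alkene transposition), or E/Z scrambling at C11=C12 through the palladium allyl intermediate. Fallback (sulfone removed by electron transfer at the alcohol oxidation level): the fallback sets out from 33. DIBAL-H (CH2Cl2, −78 °C) should give [(1E,5Z,8R,11E)-5,11-dimethyl-8-[(2E)-6-methylhepta-2,5-dien-2-yl]-13-(phenylsulfonyl)cyclotetradeca-1,5,11-trien-1-yl]methanol F3, which no longer holds a reducible enoate. Sodium amalgam, Na(Hg), with Na2HPO4 in MeOH–THF at −20 °C should cleave the C–S bond to give [(1E,5Z,8R,11E)-5,11-dimethyl-8-[(2E)-6-methylhepta-2,5-dien-2-yl]cyclotetradeca-1,5,11-trien-1-yl]methanol F4. MnO2 (CH2Cl2) should give (1E,5Z,8R,11E)-5,11-dimethyl-8-[(2E)-6-methylhepta-2,5-dien-2-yl]cyclotetradeca-1,5,11-triene-1-carbaldehyde F5, and Pinnick oxidation (NaClO2, NaH2PO4, 2-methylbut-2-ene, t-BuOH–H2O) returns to the target 35.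

3. Step 14. What may go wrong: loss of chemoselectivity between the two primary hydroxyls (chlorination or oxidation of the saturated one) or allylic transposition of the chloride. Fallback (protecting group in place of chemoselectivity): the fallback sets out from 21. t-BuMe2SiCl and imidazole should give tert-butyl{[(4Z,7R,8E)-7-(but-3-yn-1-yl)-4,8,12-trimethyltrideca-4,8,11-trien-1-yl]oxy}dimethylsilane F6. Carboalumination and hydroxymethylation as in step 13 should give (2E,6R,8Z)-12-[(tert-butyldimethylsilyl)oxy]-3,9-dimethyl-6-[(2E)-6-methylhepta-2,5-dien-2-yl]dodeca-2,8-dien-1-ol F7, now with a single free hydroxyl. MsCl, Et3N, then LiBr (THF) should give {[(4Z,7R,8E)-7-[(3E)-5-bromo-3-methylpent-3-en-1-yl]-4,8,12-trimethyltrideca-4,8,11-trien-1-yl]oxy}(tert-butyl)dimethylsilane F8. PhSO2Na (DMF) should give tert-butyldimethyl{[(4Z,7R,8E)-4,8,12-trimethyl-7-[(3E)-3-methyl-5-(phenylsulfonyl)pent-3-en-1-yl]trideca-4,8,11-trien-1-yl]oxy}silane F9. Pyridinium p-toluenesulfonate in MeOH removes the silyl group and the route is rejoined at 26.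

Further compounds
F1 | step 19 | methyl (5E,9R,10E)-2-(diethoxyphosphoryl)-9-[(2Z)-6-hydroxy-3-methylhex-2-en-1-yl]-6,10,14-trimethyl-4-(phenylsulfonyl)pentadeca-5,10,13-trienoate | CC(C)=CC/C=C(\C)[C@H](CC/C(C)=C/C(CC(C(=O)OC)P(=O)(OCC)OCC)S(=O)(=O)c1ccccc1)C/C=C(C)\CCCO
F2 | step 19 | methyl (5E,9R,10E)-2-(diethoxyphosphoryl)-6,10,14-trimethyl-9-[(2Z)-3-methyl-6-oxohex-2-en-1-yl]-4-(phenylsulfonyl)pentadeca-5,10,13-trienoate | CC(C)=CC/C=C(\C)[C@H](CC/C(C)=C/C(CC(C(=O)OC)P(=O)(OCC)OCC)S(=O)(=O)c1ccccc1)C/C=C(C)\CCC=O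
F3 | step 21 | [(1E,5Z,8R,11E)-5,11-dimethyl-8-[(2E)-6-methylhepta-2,5-dien-2-yl]-13-(phenylsulfonyl)cyclotetradeca-1,5,11-trien-1-yl]methanol | CC(C)=CC/C=C(\C)[C@H]1C/C=C(/C)CC/C=C(/CO)CC(S(=O)(=O)c2ccccc2)/C=C(\C)CC1
F4 | step 21 | [(1E,5Z,8R,11E)-5,11-dimethyl-8-[(2E)-6-methylhepta-2,5-dien-2-yl]cyclotetradeca-1,5,11-trien-1-yl]methanol | CC(C)=CC/C=C(\C)[C@H]1C/C=C(/C)CC/C=C(/CO)CC/C=C(\C)CC1
F5 | step 21 | (1E,5Z,8R,11E)-5,11-dimethyl-8-[(2E)-6-methylhepta-2,5-dien-2-yl]cyclotetradeca-1,5,11-triene-1-carbaldehyde | CC(C)=CC/C=C(\C)[C@H]1C/C=C(/C)CC/C=C(/C=O)CC/C=C(\C)CC1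
F6 | step 14 | tert-butyl{[(4Z,7R,8E)-7-(but-3-yn-1-yl)-4,8,12-trimethyltrideca-4,8,11-trien-1-yl]oxy}dimethylsilane | CC(C)=CC/C=C(\C)[C@H](CCC#C)C/C=C(C)\CCCO[Si](C)(C)C(C)(C)C
F7 | step 14 | (2E,6R,8Z)-12-[(tert-butyldimethylsilyl)oxy]-3,9-dimethyl-6-[(2E)-6-methylhepta-2,5-dien-2-yl]dodeca-2,8-dien-1-ol | CC(C)=CC/C=C(\C)[C@H](CC/C(C)=C/CO)C/C=C(C)\CCCO[Si](C)(C)C(C)(C)C
F8 | step 14 | {[(4Z,7R,8E)-7-[(3E)-5-bromo-3-methylpent-3-en-1-yl]-4,8,12-trimethyltrideca-4,8,11-trien-1-yl]oxy}(tert-butyl)dimethylsilane | CC(C)=CC/C=C(\C)[C@H](CC/C(C)=C/CBr)C/C=C(C)\CCCO[Si](C)(C)C(C)(C)C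
F9 | step 14 | tert-butyldimethyl{[(4Z,7R,8E)-4,8,12-trimethyl-7-[(3E)-3-methyl-5-(phenylsulfonyl)pent-3-en-1-yl]trideca-4,8,11-trien-1-yl]oxy}silane | CC(C)=CC/C=C(\C)[C@H](CC/C(C)=C/CS(=O)(=O)c1ccccc1)C/C=C(C)\CCCO[Si](C)(C)C(C)(C)C
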